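**Strategy.** The route rests on recasting a furan as the benzene ring. The 1,2,4-trioxygenated ring of the target (oxygens on C1, C2 and C4, pentadecyl on C6) has the same carbon–oxygen connectivity as a ring-opened 5-(benzyloxymethyl)furfural carrying the chain on furan C4. Furan C5 and C2 become C1 and C4, the benzyloxymethyl carbon becomes C2, the formyl carbon C3. In one operation, hydration opens the furan to a 2,5-dioxohexanal, whose benzyloxymethylene carbon closes onto the aldehyde (new C2–C3 bond). Aromatisation gives a hydroquinone isomeric with the furan, with O2 already benzylated. Selective O4 benzylation, O1 acetylation and hydrogenolysis finish the synthesis.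

Key step: step 5

Remark on the chemistry: the benzyl ether is kept on the oxymethyl oxygen through the key step because it blocks the enediol shift open to a free α-hydroxy ketone and delivers O2 already masked. All hydroquinone-stage compounds are assumed to be handled under argon.

Step 1
Reactants: 1 3-bromofuran-2-carbaldehyde
Product: 2 (3-bromofuran-2-yl)methanol
Conditions: NaBH4, MeOH, 0 °C
Reagents that add atoms: none
Why: Borohydride 1,2-reduction of an aryl aldehyde, to which the aryl bromide and the furan ring are inert.

Step 2
Reactants: 2 (3-bromofuran-2-yl)methanol; 3 benzyl bromide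
Product: 4 2-[(benzyloxy)methyl]-3-bromofuran
Conditions: NaH, 3, TBAI (cat.), THF, 0 °C → rt
Reagents that add atoms: none
Why: Williamson ether synthesis of a primary alkoxide with a benzylic bromide under basic conditions that spare the acid-sensitive furfuryl system.

Step 3
Reactants: 4 2-[(benzyloxy)methyl]-3-bromofuran; 5 1-bromopentadecane
Product: 7 2-[(benzyloxy)methyl]-3-pentadecylfuran, via pentadecylmagnesium bromide 6 (not isolated)
Conditions: 5, Mg, THF, 50 °C; then 4, Ni(dppp)Cl2 (3 mol %), THF, 0 °C → rt
Reagents that add atoms: none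
Why: Grignard formation followed by Kumada–Corriu cross-coupling of a 3-bromofuran with a primary alkylmagnesium halide, in which the chelating diphosphine suppresses β-hydride elimination and the benzyl ether tolerates the Grignard reagent.

Step 4
Reactants: 7 2-[(benzyloxy)methyl]-3-pentadecylfuran
Product: 10 5-[(benzyloxy)methyl]-4-pentadecylfuran-2-carbaldehyde, via furyllithium 8 (not isolated), via lithium aminoalkoxide 9 (not isolated)
Conditions: n-BuLi, THF, −78 → −20 °C; DMF, −78 °C → rt; H2O
Reagents that add atoms: N,N-dimethylformamide, CN(C)C=O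
Why: α-Lithiation of the furan at its only free α-position followed by Bouveault-type formylation with DMF, the low temperature keeping deprotonation at the ether methylenes (Wittig rearrangement) from competing.

Step 5
Reactants: 10 5-[(benzyloxy)methyl]-4-pentadecylfuran-2-carbaldehyde
Product: 14 2-(benzyloxy)-6-pentadecylbenzene-1,4-diol, via dioxohexanal 11 (not isolated), via aldol adduct 12 (not isolated), via enedione 13 (not isolated)
Conditions: Zn(OTf)2 (10 mol %), degassed 1,4-dioxane/H2O (3:1), Ar, sealed vessel, 180–220 °C; aq. Na2S2O4 work-up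
Reagents that add atoms: water, O
Why: The zinc Lewis acid and hot water should hydrate the formyl-conjugated furan at a ring α-carbon, and the hemiketal opens to 1,4-diketone 11 with a terminal aldehyde; the enol of the C5 ketone on the benzyloxymethylene side then attacks the aldehyde carbon (intramolecular aldol to 12), water is lost to give enedione 13, and two keto–enol shifts deliver arene 14 without any oxidant because 10 and 14 are isomers. The closest known reaction is the hydrothermal and zinc-triflate-promoted rearrangement of 5-(hydroxymethyl)furfural to benzene-1,2,4-triol, applied here to its O-benzyl, C4-alkyl congener in a dioxane-rich medium that dissolves the C15 chain. The one ring closes in a 6-(enolendo)-exo-trig aldol; 11–13 carry stereocentres only transiently and none remains in 14. The step needs the aldehyde and not the adjacent C2 ketone to act as acceptor (the latter would lead to a cyclopentenone): the aldehyde is the more electrophilic carbonyl, both aldols are reversible, and only the six-membered adduct can drain into the aromatic sink. The positions of the three oxygens and of the chain are fixed by the furan substitution pattern alone, and a near-neutral Lewis acid is chosen in place of mineral acid so that ionisation of the furfurylic C–O bond (loss of benzyl alcohol and formic acid along the levulinate pathway) and hydrolysis of the benzyl ethers stay slow.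

Step 6
Reactants: 14 2-(benzyloxy)-6-pentadecylbenzene-1,4-diol; 3 benzyl bromide
Product: 15 2,4-bis(benzyloxy)-6-pentadecylphenol
Conditions: 3 (1.05 equiv), K2CO3 (1.1 equiv), degassed DMF, Ar, 0 °C → rt
Reagents that add atoms: none
Why: Williamson O-alkylation under weak base should select the C4 hydroxyl, which is the more acidic one (meta to the benzyloxy group) and the only one not flanked by two ortho substituents, while exclusion of air prevents oxidation to the quinone.

Step 7
Reactants: 15 2,4-bis(benzyloxy)-6-pentadecylphenol
Product: 16 2,4-bis(benzyloxy)-6-pentadecylphenyl acetate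
Conditions: Ac2O, pyridine, DMAP (cat.), CH2Cl2, rt
Reagents that add atoms: acetic anhydride, CC(=O)OC(C)=O
Why: DMAP-catalysed acyl transfer esterifies even a di-ortho-substituted phenol, which is the only free hydroxyl left.

Step 8
Reactants: 16 2,4-bis(benzyloxy)-6-pentadecylphenyl acetate
Product: 17 2,4-dihydroxy-6-pentadecylphenyl acetate
Conditions: H2 (1 atm), 10% Pd/C, EtOAc, rt
Reagents that add atoms: none
Why: Catalytic hydrogenolysis cleaves both aryl benzyl ethers, while the aryl acetate is stable to hydrogen over palladium on carbon in a neutral aprotic solvent, which also holds back acetyl migration to the newly freed C2 hydroxyl.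

**Compound list**

1 | 3-bromofuran-2-carbaldehyde | O=Cc1occc1Br | starting material
2 | (3-bromofuran-2-yl)methanol | OCc1occc1Br | intermediate
3 | benzyl bromide | BrCc1ccccc1 | starting material
4 | 2-[(benzyloxy)methyl]-3-bromofuran | Brc1ccoc1COCc2ccccc2 | intermediate
5 | 1-bromopentadecane | CCCCCCCCCCCCCCCBr | starting material
6 | pentadecylmagnesium bromide, formed and used in solution | CCCCCCCCCCCCCCC[Mg]Br | intermediate
7 | 2-[(benzyloxy)methyl]-3-pentadecylfuran | CCCCCCCCCCCCCCCc1ccoc1COCc2ccccc2 | intermediate
8 | {5-[(benzyloxy)methyl]-4-pentadecylfuran-2-yl}lithium, formed in the flask | [Li]c1cc(CCCCCCCCCCCCCCC)c(COCc2ccccc2)o1 | intermediate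
9 | lithium {5-[(benzyloxy)methyl]-4-pentadecylfuran-2-yl}(dimethylamino)methanolate, racemic, formed in the flask | [Li+].[O-]C(N(C)C)c1cc(CCCCCCCCCCCCCCC)c(COCc2ccccc2)o1 | intermediate
10 | 5-[(benzyloxy)methyl]-4-pentadecylfuran-2-carbaldehyde | O=Cc1cc(CCCCCCCCCCCCCCC)c(COCc2ccccc2)o1 | intermediate
11 | 6-(benzyloxy)-2,5-dioxo-4-pentadecylhexanal, racemic, formed in the flask | O=CC(=O)CC(CCCCCCCCCCCCCCC)C(=O)COCc1ccccc1 | intermediate
12 | 2-(benzyloxy)-3-hydroxy-6-pentadecylcyclohexane-1,4-dione, mixture of diastereomers, formed in the flask | O=C1CC(CCCCCCCCCCCCCCC)C(=O)C(OCc2ccccc2)C1O | intermediate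
13 | 2-(benzyloxy)-6-pentadecylcyclohex-2-ene-1,4-dione, racemic, formed in the flask | O=C1CC(CCCCCCCCCCCCCCC)C(=O)C(OCc2ccccc2)=C1 | intermediate
14 | 2-(benzyloxy)-6-pentadecylbenzene-1,4-diol | CCCCCCCCCCCCCCCc1cc(O)cc(OCc2ccccc2)c1O | intermediate
15 | 2,4-bis(benzyloxy)-6-pentadecylphenol | CCCCCCCCCCCCCCCc1cc(OCc2ccccc2)cc(OCc2ccccc2)c1O | intermediate
16 | 2,4-bis(benzyloxy)-6-pentadecylphenyl acetate | CCCCCCCCCCCCCCCc1cc(OCc2ccccc2)cc(OCc2ccccc2)c1OC(C)=O | intermediate
17 | 2,4-dihydroxy-6-pentadecylphenyl acetate (no stereocentres) | CCCCCCCCCCCCCCCc1cc(O)cc(O)c1OC(C)=O | target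

**Step count and risks**

Total step count: 8. Longest linear sequence: 8 steps (1 → 17); the Grignard reagent 6 is made within step 3.

Steps most likely to fail:

1. Step 5. The furan may open only at temperatures where the furfurylic ether ionises and the chain of events turns to formic acid extrusion, where the benzyl ethers hydrolyse, or where the open-chain ketoaldehyde oligomerises. The fallback avoids the furan altogether, sets out from 3 and 6 and comes back at 15. Purchased 5-bromoresorcinol (Oc1cc(O)cc(Br)c1) would be bis-benzylated with 3 (K2CO3, DMF) to 1,3-bis(benzyloxy)-5-bromobenzene F1. Kumada–Corriu coupling of this bromide with 6 (Ni(dppp)Cl2, THF) would give 1,3-bis(benzyloxy)-5-pentadecylbenzene F2. Vilsmeier–Haack formylation (POCl3, DMF) at the position ortho to the chain and para to one benzyloxy group would proceed through the aryl iminium chloride F3 to 2,4-bis(benzyloxy)-6-pentadecylbenzaldehyde F4. Baeyer–Villiger (Dakin-type) oxidation with mCPBA would give 2,4-bis(benzyloxy)-6-pentadecylphenyl formate F5, and methanolysis (K2CO3, MeOH) would give 15, from which steps 7 and 8 follow unchanged.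

2. Step 6. Discrimination between the two hydroxyls may be incomplete (alkylation at the flanked oxygen or double alkylation), and the hydroquinone may be oxidised under base. The fallback sets out from 14, replaces selection by acidity with steric selection by a bulky silyl group, and comes back at 17. TIPSCl and imidazole (DMF, 0 °C) should silylate only the unhindered hydroxyl to give 2-(benzyloxy)-6-pentadecyl-4-[(triisopropylsilyl)oxy]phenol F6. Acetylation (Ac2O, pyridine, DMAP) would give 2-(benzyloxy)-6-pentadecyl-4-[(triisopropylsilyl)oxy]phenyl acetate F7. Desilylation with TBAF buffered by AcOH (THF, 0 °C) would give 2-(benzyloxy)-4-hydroxy-6-pentadecylphenyl acetate F8, and hydrogenolysis (H2, 10% Pd/C, EtOAc) would give 17.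

3. Step 3. Hydrodebromination and Grignard homocoupling may erode the coupling, and with excess Grignard reagent nickel may insert into the furfurylic C–O bond of the benzyl ether. The fallback sets out from 4 and comes back at 7 by a B-alkyl Suzuki–Miyaura coupling, which uses a palladium catalyst that leaves such ethers alone. Purchased 1-pentadecene (C=CCCCCCCCCCCCCC) would be hydroborated with 9-BBN (THF, rt) to 9-pentadecyl-9-borabicyclo[3.3.1]nonane F9, which would be coupled with 4 (Pd(dppf)Cl2, K3PO4, THF/H2O, 65 °C) to give 7.

**Further compounds**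

F1 | step 5 | 1,3-bis(benzyloxy)-5-bromobenzene | Brc1cc(OCc2ccccc2)cc(OCc2ccccc2)c1
F2 | step 5 | 1,3-bis(benzyloxy)-5-pentadecylbenzene | CCCCCCCCCCCCCCCc1cc(OCc2ccccc2)cc(OCc2ccccc2)c1
F3 | step 5 | N-{[2,4-bis(benzyloxy)-6-pentadecylphenyl]methylidene}-N-methylmethanaminium chloride | CCCCCCCCCCCCCCCc1cc(OCc2ccccc2)cc(OCc2ccccc2)c1C=[N+](C)C.[Cl-]
F4 | step 5 | 2,4-bis(benzyloxy)-6-pentadecylbenzaldehyde | CCCCCCCCCCCCCCCc1cc(OCc2ccccc2)cc(OCc2ccccc2)c1C=O
F5 | step 5 | 2,4-bis(benzyloxy)-6-pentadecylphenyl formate | CCCCCCCCCCCCCCCc1cc(OCc2ccccc2)cc(OCc2ccccc2)c1OC=O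
F6 | step 6 | 2-(benzyloxy)-6-pentadecyl-4-[(triisopropylsilyl)oxy]phenol | CCCCCCCCCCCCCCCc1cc(O[Si](C(C)C)(C(C)C)C(C)C)cc(OCc2ccccc2)c1O
F7 | step 6 | 2-(benzyloxy)-6-pentadecyl-4-[(triisopropylsilyl)oxy]phenyl acetate | CCCCCCCCCCCCCCCc1cc(O[Si](C(C)C)(C(C)C)C(C)C)cc(OCc2ccccc2)c1OC(C)=O
F8 | step 6 | 2-(benzyloxy)-4-hydroxy-6-pentadecylphenyl acetate | CCCCCCCCCCCCCCCc1cc(O)cc(OCc2ccccc2)c1OC(C)=O
F9 | step 3 | 9-pentadecyl-9-borabicyclo[3.3.1]nonane | CCCCCCCCCCCCCCCB1C2CCCC1CCC2
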